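**Retrosynthetic overview**

1. Target ⇐ para-oxidation (Teuber) of the (R)-2-acetoxyalkyl 3-methoxyphenol, the laboratory counterpart of the late ring oxygenation of an O-methylated alkylresorcinol.
2. That phenol ⇐ acetylation of 3-[(R)-2-hydroxypentadecyl]-5-methoxyphenol.
3. The only ring ⇐ polyketide-style C-2→C-7 aldol, aromatisation and decarboxylation (alkylresorcinol-synthase fold) of a tetraketide chain released in the flask from a 6-(2-oxoalkyl)-4-methoxypyran-2-one.
4. Tetraketide ⇐ Claisen acylation of the triketide 4-methoxy-6-methylpyran-2-one with the "starter unit" methyl (R)-3-hydroxyhexadecanoate.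
5. Starter unit ⇐ Noyori hydrogenation of methyl 3-oxohexadecanoate ⇐ methyl acetoacetate + 1-bromododecane. One ring only, formed in step 3 and oxidised to the quinone last.

Assumption: the stereocentre in the target SMILES is read as (R) (OAc > CH2-quinone > tridecyl > H), and 4-methoxy-6-methyl-2H-pyran-2-one is bought (it is also one O-methylation from triacetic acid lactone).

**Route**

Step 1
Reactants: 1 methyl acetoacetate; 2 1-bromododecane
Product: 3 methyl 3-oxohexadecanoate
Conditions: NaH, THF, 0 °C; n-BuLi, 0 °C; then 2, 0 °C → rt; aq. HCl quench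
Reagents that add atoms: none
Why: Huckin–Weiler dianion alkylation; the more basic terminal (γ) carbanion of the acetoacetate dianion is alkylated selectively by the primary bromide.

Step 2
Reactants: 3 methyl 3-oxohexadecanoate
Product: 4 methyl (R)-3-hydroxyhexadecanoate
Conditions: H2 (50 atm), RuCl2[(R)-BINAP] (0.2 mol%), MeOH, 50 °C
Reagents that add atoms: none
Why: Noyori asymmetric hydrogenation of a β-keto ester; the (R)-BINAP–Ru chelate delivers hydrogen to one face of the ketone and gives the (R)-carbinol in ≥97% ee, as for methyl (R)-3-hydroxybutanoate and (R)-3-hydroxytetradecanoate, and this is the only stereocentre of the target.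

Step 3
Reactants: 4 methyl (R)-3-hydroxyhexadecanoate; 5 4-methoxy-6-methyl-2H-pyran-2-one
Product: 9 3-[(R)-2-hydroxypentadecyl]-5-methoxyphenol, via ketopyrone 6 (not isolated), via seco acid 7 (not isolated), via resorcylic acid 8 (not isolated)
Conditions: 5 (2.2 equiv), LDA (2.2 equiv), THF, −78 °C; add Li alkoxide of 4 (4 + LDA 1.0 equiv), −78 → 0 °C; then 2 M aq. KOH, rt → 40 °C; then HCl to pH 1, 80 °C
Reagents that add atoms: none
Why: Proposed new method: the C-6-methyl lithio-pyranone is acylated by the ester of the O-lithiated hydroxy ester (crossed Claisen condensation, as lithium tert-butyl acetate is acylated by unprotected β-hydroxy esters; the second equivalent is consumed by the acidic CH2 of 6), hydroxide then opens the lactone at C-2 to the tetraketide seco acid 7, whose doubly activated C-2 adds to the C-7 ketone exactly as in the alkylresorcinol-synthase fold, E1cB dehydration and enolisation aromatise to 8, and ipso-protonation of this di-ortho-substituted p-hydroxybenzoic acid in hot acid releases CO2; the closest known reactions are the Harris/Money/Crombie base-induced conversions of 6-(2-oxoalkyl)pyran-2-ones (tetraacetic lactone and its ethers) into orsellinic acids and orcinols; no stereocentre is formed, and the carbinol centre of 4 survives because the C-7 carbonyl stays enolised towards C-6 in base, which disfavours retro-aldol cleavage and β-elimination.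

Step 4
Reactants: 9 3-[(R)-2-hydroxypentadecyl]-5-methoxyphenol
Product: 11 (R)-1-(3-hydroxy-5-methoxyphenyl)pentadecan-2-yl acetate, via diacetate 10 (not isolated)
Conditions: Ac2O (2.5 equiv), pyridine, DMAP (cat.), CH2Cl2, rt; then pyrrolidine, 0 °C
Reagents that add atoms: acetic anhydride, CC(=O)OC(C)=O
Why: DMAP-catalysed acetylation of both hydroxyls, then chemoselective aminolysis of the aryl acetate (phenoxide is a far better leaving group than a secondary alkoxide); the C–O bond at the stereocentre is never broken, so configuration is retained.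

Step 5
Reactants: 11 (R)-1-(3-hydroxy-5-methoxyphenyl)pentadecan-2-yl acetate
Product: 12 (R)-1-(5-methoxy-3,6-dioxocyclohexa-1,4-dien-1-yl)pentadecan-2-yl acetate
Conditions: (KSO3)2NO (2.5 equiv), KH2PO4 buffer, H2O–acetone, rt
Reagents that add atoms: Fremy's salt (dipotassium nitrosodisulfonate), [K+].[K+].[O]N(S(=O)(=O)[O-])S(=O)(=O)[O-]
Why: Teuber oxidation; the phenoxyl radical is trapped by a second nitrosodisulfonate at the free para carbon (between OMe and the side chain) and collapses to the 2-methoxy-6-alkyl-1,4-benzoquinone, as in the preparation of primin from 3-methoxy-5-pentylphenol; the buffered, near-neutral medium leaves the acetate and the stereocentre untouched.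

**Compound list**

1 | methyl acetoacetate | CC(=O)CC(=O)OC | starting material
2 | 1-bromododecane | CCCCCCCCCCCCBr | starting material
3 | methyl 3-oxohexadecanoate | CCCCCCCCCCCCCC(=O)CC(=O)OC | intermediate
4 | methyl (R)-3-hydroxyhexadecanoate | CCCCCCCCCCCCC[C@H](CC(=O)OC)O | intermediate
5 | 4-methoxy-6-methyl-2H-pyran-2-one | COC1=CC(=O)OC(C)=C1 | starting material
6 | 6-[(R)-4-hydroxy-2-oxoheptadecyl]-4-methoxy-2H-pyran-2-one (ketopyrone) | CCCCCCCCCCCCC[C@H](CC(=O)CC1=CC(OC)=CC(=O)O1)O | intermediate
7 | (2E,9R)-9-hydroxy-3-methoxy-5,7-dioxodocos-2-enoic acid (seco acid) | CCCCCCCCCCCCC[C@H](CC(=O)CC(=O)C/C(OC)=C\C(O)=O)O | intermediate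
8 | 4-hydroxy-6-[(R)-2-hydroxypentadecyl]-2-methoxybenzoic acid (resorcylic acid) | CCCCCCCCCCCCC[C@H](Cc1cc(O)cc(OC)c1C(O)=O)O | intermediate
9 | 3-[(R)-2-hydroxypentadecyl]-5-methoxyphenol | CCCCCCCCCCCCC[C@H](Cc1cc(O)cc(OC)c1)O | intermediate
10 | (R)-1-(3-acetoxy-5-methoxyphenyl)pentadecan-2-yl acetate (diacetate) | CCCCCCCCCCCCC[C@H](Cc1cc(OC(C)=O)cc(OC)c1)OC(C)=O | intermediate
11 | (R)-1-(3-hydroxy-5-methoxyphenyl)pentadecan-2-yl acetate | CCCCCCCCCCCCC[C@H](Cc1cc(O)cc(OC)c1)OC(C)=O | intermediate
12 | (R)-1-(5-methoxy-3,6-dioxocyclohexa-1,4-dien-1-yl)pentadecan-2-yl acetate | CCCCCCCCCCCCC[C@H](CC1=CC(=O)C=C(OC)C1=O)OC(C)=O | target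

**Totals**

Total step count: 5. Longest linear sequence: 5 (1 → 3 → 4 → 9 → 11 → 12; pyranone 5 enters in step 3).

**Steps most likely to fail and fallbacks**

Step 3 (highest risk). Possible failures are sluggish acylation by the β-alkoxide ester, loss of the methyl ether by conjugate addition–elimination of hydroxide, retro-aldol cleavage of the β-hydroxy ketone, and slow decarboxylation. The fallback sets out from 4 and comes back at 9, with O-methylation moved after ring formation. The lithium alkoxide of 4 is added to the more nucleophilic dianion of triacetic acid lactone (4-hydroxy-6-methyl-2H-pyran-2-one, 2 LDA per lactone, THF, −78 → 0 °C; Harris acylation) to give 4-hydroxy-6-[(R)-4-hydroxy-2-oxoheptadecyl]-2H-pyran-2-one F1. Aqueous 2 M KOH at rt converts this into 2,4-dihydroxy-6-[(R)-2-hydroxypentadecyl]benzoic acid F2, which loses CO2 on acidification and warming to give 5-[(R)-2-hydroxypentadecyl]benzene-1,3-diol F3. Mono-O-methylation (MeI 1.0 equiv, K2CO3, acetone; statistical, with diol and dimethyl ether separated and the diol recycled) then gives 9.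

Step 4. Possible failures are incomplete discrimination between the aryl and the secondary acetate, or acetyl scrambling. The fallback sets out from 9 and comes back at 11, replacing kinetic selectivity by a protecting-group sequence. The phenol alone is benzylated (BnBr, K2CO3, acetone, reflux) to give (R)-1-[3-(benzyloxy)-5-methoxyphenyl]pentadecan-2-ol F4. The carbinol is acetylated (Ac2O, pyridine, DMAP) to give (R)-1-[3-(benzyloxy)-5-methoxyphenyl]pentadecan-2-yl acetate F5. Hydrogenolysis (H2, Pd/C, EtOAc) then frees the phenol and gives 11.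

Step 5. Possible failures are ortho-quinone formation, over-oxidation of the electrophilic product, or capricious Fremy's salt. The fallback sets out from 8 and comes back at 12; 8 is isolated by stopping step 3 after the KOH stage with cold acidification to pH 3 and extraction, without heating. Ipso-oxidative decarboxylation of this p-hydroxybenzoic acid (PhI(OAc)2 2.2 equiv, MeCN–H2O, 0 °C) gives 2-[(R)-2-hydroxypentadecyl]-6-methoxycyclohexa-2,5-diene-1,4-dione F6, with the carboxyl carbon fixing the position of the second quinone carbonyl. The only remaining hydroxyl is then acetylated (Ac2O, pyridine, CH2Cl2, 0 °C) to give 12.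

**Further compounds**

F1 | step 3 | 4-hydroxy-6-[(R)-4-hydroxy-2-oxoheptadecyl]-2H-pyran-2-one | CCCCCCCCCCCCC[C@H](CC(=O)CC1=CC(O)=CC(=O)O1)O
F2 | step 3 | 2,4-dihydroxy-6-[(R)-2-hydroxypentadecyl]benzoic acid | CCCCCCCCCCCCC[C@H](Cc1cc(O)cc(O)c1C(O)=O)O
F3 | step 3 | 5-[(R)-2-hydroxypentadecyl]benzene-1,3-diol | CCCCCCCCCCCCC[C@H](Cc1cc(O)cc(O)c1)O
F4 | step 4 | (R)-1-[3-(benzyloxy)-5-methoxyphenyl]pentadecan-2-ol | CCCCCCCCCCCCC[C@H](Cc1cc(OCc2ccccc2)cc(OC)c1)O
F5 | step 4 | (R)-1-[3-(benzyloxy)-5-methoxyphenyl]pentadecan-2-yl acetate | CCCCCCCCCCCCC[C@H](Cc1cc(OCc2ccccc2)cc(OC)c1)OC(C)=O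
F6 | step 5 | 2-[(R)-2-hydroxypentadecyl]-6-methoxycyclohexa-2,5-diene-1,4-dione | CCCCCCCCCCCCC[C@H](CC1=CC(=O)C=C(OC)C1=O)O
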